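**Strategy.** The isoflavanone is disconnected at O1–C2. C2 of ring C is a bare methylene flanked by O1 and the stereogenic C3. Ring C can therefore be closed by 6-endo-trig addition of the ring A phenol to the terminal carbon of a C2=C3 α-aryl enone. The C3=C4 enol so formed is protonated face-selectively under a chiral phosphoric acid, so one operation forms O1–C2, ring C and the sole stereocentre. The precursor is a 1-(2-hydroxyaryl)-2-arylprop-2-en-1-one carrying triisopropylsilyl ethers on the 7- and 2'-oxygens. It is generated by a neutral MnO2 oxidation so that no base ever meets it, and it is unmasked at the end by buffered fluoride to spare the labile C3 centre.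

Key step: step 10

Remarks on the chemistry:
- The target SMILES encodes the (3S) configuration (CIP order at C3: C4 > C2 > C1' > H), and the route is aimed at that enantiomer.
- The sense of induction of the chiral acid in step 10 cannot be predicted with confidence. The TRIP enantiomer to be used is the one that delivers (3S).

**Ring B fragment**

Step 1
Reactants: 1 paeonol, 1-(2-hydroxy-4-methoxyphenyl)ethanone
Product: 2 1-(5-bromo-2-hydroxy-4-methoxyphenyl)ethanone
Conditions: NBS (1.05 equiv), MeCN, 0 °C to rt
Reagents that add atoms: N-bromosuccinimide, O=C1CCC(=O)N1Br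
Why: Electrophilic aromatic bromination is directed to C5, which is para to the free phenol, ortho to the methoxy group and unhindered, whereas C3 lies between the two oxygens and C6 is deactivated by the acetyl group.

Step 2
Reactants: 2 1-(5-bromo-2-hydroxy-4-methoxyphenyl)ethanone
Product: 3 1-[5-bromo-4-methoxy-2-(triisopropylsilyloxy)phenyl]ethanone
Conditions: TIPSOTf, 2,6-lutidine, CH2Cl2, 0 °C
Reagents that add atoms: triisopropylsilyl trifluoromethanesulfonate, CC(C)[Si](OS(=O)(=O)C(F)(F)F)(C(C)C)C(C)C
Why: O-Silylation with the silyl triflate overcomes the low reactivity of the phenol that is hydrogen-bonded to the acetyl group, and the bulky triisopropylsilyl ether is chosen because it should resist the later basic and organometallic steps yet leave with buffered fluoride at the end.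

Step 3
Reactants: 3 1-[5-bromo-4-methoxy-2-(triisopropylsilyloxy)phenyl]ethanone; 4 tributyl(3-methylbut-2-enyl)stannane
Product: 5 1-[4-methoxy-5-(3-methylbut-2-enyl)-2-(triisopropylsilyloxy)phenyl]ethanone
Conditions: Pd(PPh3)4 (5 mol%), DMF, 90 °C
Reagents that add atoms: none
Why: Stille cross-coupling of the aryl bromide with the allylic stannane should deliver the linear prenyl arene, since reductive elimination from the σ-allyl palladium species bonded through its unsubstituted terminus is favoured, and the ketone and the silyl ether are inert to the neutral conditions.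

Step 4
Reactants: 5 1-[4-methoxy-5-(3-methylbut-2-enyl)-2-(triisopropylsilyloxy)phenyl]ethanone
Product: 7 1-[4-methoxy-5-(3-methylbut-2-enyl)-2-(triisopropylsilyloxy)phenyl]ethenyl trifluoromethanesulfonate, via the potassium enolate 6 (not isolated)
Conditions: KN(SiMe3)2 (1.05 equiv), THF, −78 °C; then Comins' reagent, −78 °C; chromatography on Et3N-deactivated silica
Reagents that add atoms: Comins' reagent, N-(5-chloropyridin-2-yl)-1,1,1-trifluoro-N-(trifluoromethylsulfonyl)methanesulfonamide, O=S(=O)(N(c1ccc(Cl)cn1)S(=O)(=O)C(F)(F)F)C(F)(F)F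
Why: Kinetic deprotonation of the only enolisable position, the acetyl methyl group, followed by O-sulfonylation of the enolate at −78 °C with the reactive pyridyl triflimide (enol triflate formation) should give the 1-arylethenyl triflate before the 2'-silyl group can migrate.

**Ring A fragment**

Step 5
Reactants: 8 2,4-dihydroxybenzaldehyde
Product: 9 2-hydroxy-4-(triisopropylsilyloxy)benzaldehyde
Conditions: TIPSCl (1.05 equiv), imidazole, CH2Cl2, 0 °C
Reagents that add atoms: chlorotriisopropylsilane, CC(C)[Si](Cl)(C(C)C)C(C)C
Why: Regioselective silylation occurs at the 4-hydroxyl because the 2-hydroxyl is tied up in a hydrogen bond to the formyl group and is the more hindered and less nucleophilic of the two.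

Step 6
Reactants: 9 2-hydroxy-4-(triisopropylsilyloxy)benzaldehyde
Product: 10 2-(prop-2-enyloxy)-4-(triisopropylsilyloxy)benzaldehyde
Conditions: allyl alcohol, PPh3, DIAD, THF, 0 °C to rt
Reagents that add atoms: allyl alcohol (prop-2-en-1-ol), C=CCO
Why: Mitsunobu etherification alkylates the acidic salicylaldehyde-type phenol under neutral conditions, which avoids carbonate bases that could cleave the aryl silyl ether para to the formyl group.

**Fragment union and end-game**

Step 7
Reactants: 7 1-[4-methoxy-5-(3-methylbut-2-enyl)-2-(triisopropylsilyloxy)phenyl]ethenyl trifluoromethanesulfonate; 10 2-(prop-2-enyloxy)-4-(triisopropylsilyloxy)benzaldehyde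
Product: 11 (±)-1-[2-(prop-2-enyloxy)-4-(triisopropylsilyloxy)phenyl]-2-[4-methoxy-5-(3-methylbut-2-enyl)-2-(triisopropylsilyloxy)phenyl]prop-2-en-1-ol
Conditions: CrCl2 (4 equiv), NiCl2 (2 mol%), DMF, rt; aqueous work-up
Reagents that add atoms: none
Why: Nozaki–Hiyama–Kishi coupling (nickel-catalysed, chromium-mediated addition of the alkenyl triflate to the aldehyde) is chemoselective for the aldehyde, is not basic enough to move silyl groups, and forms the carbinol centre as a racemate that is erased in step 9.

Step 8
Reactants: 11 (±)-1-[2-(prop-2-enyloxy)-4-(triisopropylsilyloxy)phenyl]-2-[4-methoxy-5-(3-methylbut-2-enyl)-2-(triisopropylsilyloxy)phenyl]prop-2-en-1-ol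
Product: 12 (±)-2-{1-hydroxy-2-[4-methoxy-5-(3-methylbut-2-enyl)-2-(triisopropylsilyloxy)phenyl]prop-2-enyl}-5-(triisopropylsilyloxy)phenol
Conditions: Pd(PPh3)4 (5 mol%), morpholine, THF, rt
Reagents that add atoms: none
Why: Zerovalent palladium ionises the aryl allyl ether to a π-allyl complex that morpholine captures (Tsuji–Trost deallylation), which frees the ring A phenol at the carbinol stage, before any enone is present that the amine or a phenoxide could attack.

Step 9
Reactants: 12 (±)-2-{1-hydroxy-2-[4-methoxy-5-(3-methylbut-2-enyl)-2-(triisopropylsilyloxy)phenyl]prop-2-enyl}-5-(triisopropylsilyloxy)phenol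
Product: 13 1-[2-hydroxy-4-(triisopropylsilyloxy)phenyl]-2-[4-methoxy-5-(3-methylbut-2-enyl)-2-(triisopropylsilyloxy)phenyl]prop-2-en-1-one
Conditions: activated MnO2 (excess), CH2Cl2, rt; filtration through Celite, concentration cold, used at once in step 10
Reagents that add atoms: none
Why: MnO2 oxidises the alcohol that is both benzylic and allylic under neutral heterogeneous conditions, so the enone should form without base and its phenol should stay hydrogen-bonded to the new carbonyl group instead of adding to the alkene.

Step 10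
Reactants: 13 1-[2-hydroxy-4-(triisopropylsilyloxy)phenyl]-2-[4-methoxy-5-(3-methylbut-2-enyl)-2-(triisopropylsilyloxy)phenyl]prop-2-en-1-one
Product: 15 (3S)-3-[4-methoxy-5-(3-methylbut-2-enyl)-2-(triisopropylsilyloxy)phenyl]-7-(triisopropylsilyloxy)chroman-4-one, via the chromen-4-ol enol 14 (not isolated)
Conditions: TRIP [3,3'-bis(2,4,6-triisopropylphenyl)-1,1'-binaphthyl-2,2'-diyl hydrogen phosphate] (10 mol%, enantiomer giving 15), toluene, −40 °C; filtration through a short pad of neutral silica
Reagents that add atoms: none
Why: Proposed new method: the phosphoric acid should replace the intramolecular O–H···O=C hydrogen bond of 13, its P–OH activating the C4 carbonyl and its P=O accepting the ring A phenol proton, so that O1 adds to the terminal C2 methylene and gives the catalyst-bound enol 14, which the same acid then protonates at C3 while taking back the enol proton. The closest known reaction types are organocatalytic asymmetric intramolecular oxa-Michael cyclisations of 2'-hydroxychalcones to flavanones and conjugate addition–enantioselective protonation cascades of α-substituted enones and acrylates under chiral Brønsted acids. Ring C closes in the 6-endo-trig mode, both alkene carbons (C2 and C3) ending inside the new ring. The C3 stereocentre is set by the chiral phosphate, which shields one face of the planar enol during proton transfer. The step needs the catalysed pathway to outrun uncatalysed closure and any later enolisation: the substrate's own hydrogen bond keeps the phenol unreactive in cold toluene without base, the weakly acidic medium should not enolise the α-aryl ketone product at −40 °C, and the 2'-oxygen is silylated so that only the ring A oxygen can add.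

Step 11
Reactants: 15 (3S)-3-[4-methoxy-5-(3-methylbut-2-enyl)-2-(triisopropylsilyloxy)phenyl]-7-(triisopropylsilyloxy)chroman-4-one
Product: 16 (3S)-7-hydroxy-3-[2-hydroxy-4-methoxy-5-(3-methylbut-2-enyl)phenyl]chroman-4-one (CNP0227207.1)
Conditions: Bu4NF, AcOH (one equivalent of each per silyl group), THF, 0 °C
Reagents that add atoms: none
Why: Fluoride cleaves both aryl silyl ethers (desilylation) while acetic acid keeps the medium close to neutral, so the configurationally labile α-aryl ketone centre C3 should not enolise and the prenyl alkene is not exposed to strong acid.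

**Compound list**

1 | paeonol, 1-(2-hydroxy-4-methoxyphenyl)ethanone | CC(=O)c1ccc(OC)cc1O | starting material
2 | 1-(5-bromo-2-hydroxy-4-methoxyphenyl)ethanone | CC(=O)c1cc(Br)c(OC)cc1O | intermediate
3 | 1-[5-bromo-4-methoxy-2-(triisopropylsilyloxy)phenyl]ethanone | CC(=O)c1cc(Br)c(OC)cc1O[Si](C(C)C)(C(C)C)C(C)C | intermediate
4 | tributyl(3-methylbut-2-enyl)stannane | CCCC[Sn](CCCC)(CCCC)CC=C(C)C | starting material
5 | 1-[4-methoxy-5-(3-methylbut-2-enyl)-2-(triisopropylsilyloxy)phenyl]ethanone | CC(=O)c1cc(CC=C(C)C)c(OC)cc1O[Si](C(C)C)(C(C)C)C(C)C | intermediate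
6 | potassium 1-[4-methoxy-5-(3-methylbut-2-enyl)-2-(triisopropylsilyloxy)phenyl]ethenolate (not isolated) | [K+].[O-]C(=C)c1cc(CC=C(C)C)c(OC)cc1O[Si](C(C)C)(C(C)C)C(C)C | intermediate
7 | 1-[4-methoxy-5-(3-methylbut-2-enyl)-2-(triisopropylsilyloxy)phenyl]ethenyl trifluoromethanesulfonate | C=C(OS(=O)(=O)C(F)(F)F)c1cc(CC=C(C)C)c(OC)cc1O[Si](C(C)C)(C(C)C)C(C)C | intermediate
8 | 2,4-dihydroxybenzaldehyde | O=Cc1ccc(O)cc1O | starting material
9 | 2-hydroxy-4-(triisopropylsilyloxy)benzaldehyde | O=Cc1ccc(O[Si](C(C)C)(C(C)C)C(C)C)cc1O | intermediate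
10 | 2-(prop-2-enyloxy)-4-(triisopropylsilyloxy)benzaldehyde | O=Cc1ccc(O[Si](C(C)C)(C(C)C)C(C)C)cc1OCC=C | intermediate
11 | (±)-1-[2-(prop-2-enyloxy)-4-(triisopropylsilyloxy)phenyl]-2-[4-methoxy-5-(3-methylbut-2-enyl)-2-(triisopropylsilyloxy)phenyl]prop-2-en-1-ol | C=C(C(O)c1ccc(O[Si](C(C)C)(C(C)C)C(C)C)cc1OCC=C)c1cc(CC=C(C)C)c(OC)cc1O[Si](C(C)C)(C(C)C)C(C)C | intermediate
12 | (±)-2-{1-hydroxy-2-[4-methoxy-5-(3-methylbut-2-enyl)-2-(triisopropylsilyloxy)phenyl]prop-2-enyl}-5-(triisopropylsilyloxy)phenol | C=C(C(O)c1ccc(O[Si](C(C)C)(C(C)C)C(C)C)cc1O)c1cc(CC=C(C)C)c(OC)cc1O[Si](C(C)C)(C(C)C)C(C)C | intermediate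
13 | 1-[2-hydroxy-4-(triisopropylsilyloxy)phenyl]-2-[4-methoxy-5-(3-methylbut-2-enyl)-2-(triisopropylsilyloxy)phenyl]prop-2-en-1-one (key-step precursor) | C=C(C(=O)c1ccc(O[Si](C(C)C)(C(C)C)C(C)C)cc1O)c1cc(CC=C(C)C)c(OC)cc1O[Si](C(C)C)(C(C)C)C(C)C | intermediate
14 | 3-[4-methoxy-5-(3-methylbut-2-enyl)-2-(triisopropylsilyloxy)phenyl]-7-(triisopropylsilyloxy)-2H-chromen-4-ol (not isolated) | OC1=C(c2cc(CC=C(C)C)c(OC)cc2O[Si](C(C)C)(C(C)C)C(C)C)COc2cc(O[Si](C(C)C)(C(C)C)C(C)C)ccc12 | intermediate
15 | (3S)-3-[4-methoxy-5-(3-methylbut-2-enyl)-2-(triisopropylsilyloxy)phenyl]-7-(triisopropylsilyloxy)chroman-4-one | COc1cc(O[Si](C(C)C)(C(C)C)C(C)C)c([C@H]2COc3cc(O[Si](C(C)C)(C(C)C)C(C)C)ccc3C2=O)cc1CC=C(C)C | intermediate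
16 | (3S)-7-hydroxy-3-[2-hydroxy-4-methoxy-5-(3-methylbut-2-enyl)phenyl]chroman-4-one | COc1cc(O)c([C@H]2COc3cc(O)ccc3C2=O)cc1CC=C(C)C | target

**Step count.** Total: 11 steps. Longest linear sequence: 9 steps (steps 1–4, then 7–11); the ring A branch (steps 5–6) joins at step 7.

**Steps most likely to fail**

1. Step 10 (proposed new method). The proton transfer to the enol may discriminate poorly between its two faces, or uncatalysed ring closure may compete and erode the enantiomeric purity. The fallback uses known chemistry and sets out from 13. Ring closure with catalytic Et3N in CH2Cl2 should give the racemic isoflavanone, (±)-3-[4-methoxy-5-(3-methylbut-2-enyl)-2-(triisopropylsilyloxy)phenyl]-7-(triisopropylsilyloxy)chroman-4-one F1. O-Acylation of its hindered, aryl-stabilised enolate with allyl chloroformate (LiN(SiMe3)2, THF, −78 °C) should give the allyl enol carbonate F2. Palladium-catalysed decarboxylative enantioselective protonation (Pd2(dba)3, t-Bu-PHOX as whichever enantiomer delivers (3S)-15, Meldrum's acid as proton donor, dioxane, rt) then sets C3 and rejoins the route at 15.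

2. Step 4. Under the strongly basic enolisation the 2'-silyl group may migrate to the enolate oxygen, the product may eliminate to the arylalkyne, or the electron-rich alkenyl triflate may ionise during purification. The fallback avoids the enolate and sets out from 5. Condensation with 1,2-bis(tert-butyldimethylsilyl)hydrazine (Sc(OTf)3 cat.) should give the N-silyl hydrazone F3. Iodine and 1,1,3,3-tetramethylguanidine (THF, 0 °C; Barton vinyl iodide synthesis) should convert it into the alkenyl iodide F4. F4 is coupled with 10 under the CrCl2/NiCl2 conditions of step 7 and comes back to the route at 11.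

3. Step 3. Regiocontrol in the allyl transfer may be lost, with coupling through the γ-carbon giving the 1,1-dimethylallyl isomer. The fallback sets out from 3. Stille coupling with allyltributylstannane (Pd(PPh3)4, DMF, 90 °C), which has no regiochemical ambiguity, should give the allylarene F5. Cross-metathesis with excess 2-methylbut-2-ene (second-generation Grubbs catalyst, CH2Cl2, 40 °C) then installs the trisubstituted alkene and returns to the route at 5.

**Further compounds**

F1 | step 10 | (±)-3-[4-methoxy-5-(3-methylbut-2-enyl)-2-(triisopropylsilyloxy)phenyl]-7-(triisopropylsilyloxy)chroman-4-one | COc1cc(O[Si](C(C)C)(C(C)C)C(C)C)c(C2COc3cc(O[Si](C(C)C)(C(C)C)C(C)C)ccc3C2=O)cc1CC=C(C)C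
F2 | step 10 | prop-2-enyl 3-[4-methoxy-5-(3-methylbut-2-enyl)-2-(triisopropylsilyloxy)phenyl]-7-(triisopropylsilyloxy)-2H-chromen-4-yl carbonate | C=CCOC(=O)OC1=C(c2cc(CC=C(C)C)c(OC)cc2O[Si](C(C)C)(C(C)C)C(C)C)COc2cc(O[Si](C(C)C)(C(C)C)C(C)C)ccc12
F3 | step 4 | N-(tert-butyldimethylsilyl)hydrazone of 1-[4-methoxy-5-(3-methylbut-2-enyl)-2-(triisopropylsilyloxy)phenyl]ethanone | CC(=NN[Si](C)(C)C(C)(C)C)c1cc(CC=C(C)C)c(OC)cc1O[Si](C(C)C)(C(C)C)C(C)C
F4 | step 4 | [2-(1-iodoethenyl)-5-methoxy-4-(3-methylbut-2-enyl)phenoxy]triisopropylsilane | C=C(I)c1cc(CC=C(C)C)c(OC)cc1O[Si](C(C)C)(C(C)C)C(C)C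
F5 | step 3 | 1-[4-methoxy-5-(prop-2-enyl)-2-(triisopropylsilyloxy)phenyl]ethanone | CC(=O)c1cc(CC=C)c(OC)cc1O[Si](C(C)C)(C(C)C)C(C)C
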